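**Retrosynthetic overview**
- The last bond made is the amidine C–N bond between the 2-amino group of the fully substituted 2-aminoimidazole and C4 of silyl-activated 1-methylparabanic acid.
- The key bond is imidazole C4–CH2, made by Negishi coupling of a 2-[bis(Boc)amino]imidazol-4-yl triflate with 4-methoxybenzylzinc chloride; acid then removes both Boc groups and the MOM ether.
- The triflate comes from creatinine: Knoevenagel condensation at C5 with the MOM-protected aldehyde, alkene hydrogenation, di-Boc protection and enolate O-triflation, which aromatises the ring without an oxidant.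
- Feature on which the strategy rests: N1–CH3, C2–NH2, N3, C4 and C5 of the imidazole are the ring atoms of creatinine. Its C5 methylene takes the 3-hydroxy-4,5-dimethoxybenzyl group, and its C4 carbonyl marks the carbon that receives the 4-methoxybenzyl group.
- Ring order: no ring is built. The imidazole ring is bought as creatinine and becomes aromatic in step 5; the imidazole-2,5-dione ring is bought as 1-methylparabanic acid and attached last.

Key step: step 7

Assumption: the second Boc group introduced in step 4 is drawn on the exocyclic nitrogen; an isomer carrying it on N3 would have no N–H either and would converge on the same free 2-aminoimidazole after the acid step.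

**Step 1**
Reactants: 1 3-hydroxy-4,5-dimethoxybenzaldehyde
Product: 2 3,4-dimethoxy-5-(methoxymethoxy)benzaldehyde
Conditions: MOMCl, iPr2NEt, CH2Cl2, 0 °C to rt
Reagents that add atoms: chloromethyl methyl ether (MOMCl), COCCl
Why: Williamson-type O-alkylation of the phenol gives an acetal that should survive amine base, hydrogenation, KN(SiMe3)2 and the organozinc reagent and that leaves together with the Boc groups in acid.

**Step 2**
Reactants: 2 3,4-dimethoxy-5-(methoxymethoxy)benzaldehyde; 3 creatinine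
Product: 4 (Z)-2-amino-5-[3,4-dimethoxy-5-(methoxymethoxy)benzylidene]-1-methyl-1,5-dihydro-4H-imidazol-4-one (Z drawn; the E isomer would serve equally)
Conditions: piperidine (0.5 equiv.), n-BuOH, reflux
Reagents that add atoms: none
Why: Knoevenagel condensation at the C5 methylene of creatinine, which is activated by the C4 carbonyl, is a known reaction with aryl aldehydes, and the basic medium spares the MOM ether.

**Step 3**
Reactants: 4 (Z)-2-amino-5-[3,4-dimethoxy-5-(methoxymethoxy)benzylidene]-1-methyl-1,5-dihydro-4H-imidazol-4-one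
Product: 5 rac-2-amino-5-[3,4-dimethoxy-5-(methoxymethoxy)benzyl]-1-methyl-1,5-dihydro-4H-imidazol-4-one
Conditions: H2 (3 atm), 10% Pd/C, MeOH–AcOH (10:1), rt
Reagents that add atoms: none
Why: heterogeneous catalytic hydrogenation of the trisubstituted arylidene alkene leaves the aryl ethers, the acetal and the acylguanidine untouched; the new C5 stereocentre is formed without control (racemic) and is erased again in step 5.

**Step 4**
Reactants: 5 rac-2-amino-5-[3,4-dimethoxy-5-(methoxymethoxy)benzyl]-1-methyl-1,5-dihydro-4H-imidazol-4-one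
Product: 6 rac-2-[bis(tert-butoxycarbonyl)amino]-5-[3,4-dimethoxy-5-(methoxymethoxy)benzyl]-1-methyl-1,5-dihydro-4H-imidazol-4-one
Conditions: Boc2O (2.3 equiv.), DMAP (0.1 equiv.), Et3N, THF, 0 °C to rt
Reagents that add atoms: di-tert-butyl dicarbonate (Boc2O), CC(C)(C)OC(=O)OC(=O)OC(C)(C)C
Why: DMAP-catalysed exhaustive N-acylation of the amidine NH2, as known for 2-aminoazoles and 2-aminoazines, removes both N–H protons so that C5–H is the only acidic site left for step 5.

**Step 5**
Reactants: 6 rac-2-[bis(tert-butoxycarbonyl)amino]-5-[3,4-dimethoxy-5-(methoxymethoxy)benzyl]-1-methyl-1,5-dihydro-4H-imidazol-4-one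
Product: 7 2-[bis(tert-butoxycarbonyl)amino]-5-[3,4-dimethoxy-5-(methoxymethoxy)benzyl]-1-methyl-1H-imidazol-4-yl trifluoromethanesulfonate
Conditions: KN(SiMe3)2 (1.1 equiv.), THF, −78 °C; then PhNTf2 (1.2 equiv.), −78 to 0 °C
Reagents that add atoms: N-phenylbis(trifluoromethanesulfonimide) (PhNTf2), O=S(=O)(N(c1ccccc1)S(=O)(=O)C(F)(F)F)C(F)(F)F
Why: Proposed new method: the hindered amide base removes C5–H, the only acidic proton, to give an aromatic 4-oxidoimidazole whose oxygen is the hardest and most accessible site for sulfonyl transfer from PhNTf2, so the ring should be aromatised as the O-triflate without an oxidant; the closest known reaction type is the O-triflation of lactam and azolone enolates (N-acyl lactams, pyrazolones, oxazol-4-ones) with PhNTf2, which has not been shown for 2-aminoimidazol-4-ones.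

**Step 6**
Reactants: 8 4-methoxybenzyl chloride
Product: 9 4-methoxybenzylzinc chloride (LiCl-containing THF solution, titrated with iodine and used as such)
Conditions: Zn dust (1.5 equiv., activated with BrCH2CH2Br and Me3SiCl), LiCl (1.5 equiv.), THF, rt
Reagents that add atoms: zinc, [Zn]
Why: LiCl-promoted oxidative insertion of zinc metal into the benzylic C–Cl bond is a known route to benzylzinc chlorides, and slow addition of the chloride should keep Wurtz homocoupling low.

**Step 7**
Reactants: 7 2-[bis(tert-butoxycarbonyl)amino]-5-[3,4-dimethoxy-5-(methoxymethoxy)benzyl]-1-methyl-1H-imidazol-4-yl trifluoromethanesulfonate; 9 4-methoxybenzylzinc chloride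
Product: 10 2-[bis(tert-butoxycarbonyl)amino]-5-[3,4-dimethoxy-5-(methoxymethoxy)benzyl]-4-(4-methoxybenzyl)-1-methyl-1H-imidazole
Conditions: Pd(OAc)2 (3 mol%), SPhos (6 mol%), 9 (1.5 equiv.), THF, rt to 50 °C
Reagents that add atoms: none
Why: Proposed new method: Pd(OAc)2 is reduced by the organozinc reagent to an SPhos-bound zerovalent palladium species that inserts into the C4–O bond of the triflate; the benzyl group then passes from zinc to palladium, and reductive elimination from divalent palladium forms the C4(sp2)–CH2(sp3) bond, with no β-hydrogen on the benzyl group to divert the intermediate. The closest known reaction type is the Negishi coupling of aryl and heteroaryl triflates (pyridyl, pyrazolyl, oxazolyl) with benzylzinc chlorides under Pd(OAc)2 and SPhos, which has not been shown for a 2-aminoimidazol-4-yl triflate. No ring is closed and no stereocentre is formed. The step needs cleavage of the C–O bond and not of the S–O bond of the triflate, and a ring poor enough in electrons for oxidative addition; the two Boc groups take the donor character from the C2 nitrogen and leave no N–H that could quench the zinc reagent or bind palladium. The positions of the two benzyl groups cannot be exchanged, because the C5 group entered by condensation at the creatinine methylene and the triflate oxygen is the former C4 carbonyl oxygen.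

**Step 8**
Reactants: 10 2-[bis(tert-butoxycarbonyl)amino]-5-[3,4-dimethoxy-5-(methoxymethoxy)benzyl]-4-(4-methoxybenzyl)-1-methyl-1H-imidazole
Product: 11 2-amino-5-(3-hydroxy-4,5-dimethoxybenzyl)-4-(4-methoxybenzyl)-1-methyl-1H-imidazole
Conditions: HCl (3 M in MeOH), 0 to 40 °C; then aq. NaHCO3
Reagents that add atoms: none
Why: acidolysis cleaves both tert-butyl carbamates (loss of the tert-butyl cation, then decarboxylation) and the MOM acetal in one operation, and methanol traps the methoxymethyl cation as dimethoxymethane so that no formaldehyde should reach the nucleophilic 2-aminoimidazole.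

**Step 9**
Reactants: 11 2-amino-5-(3-hydroxy-4,5-dimethoxybenzyl)-4-(4-methoxybenzyl)-1-methyl-1H-imidazole; 12 1-methylparabanic acid
Product: 14 4-({5-[(3-hydroxy-4,5-dimethoxyphenyl)methyl]-4-[(4-methoxyphenyl)methyl]-1-methyl-1H-imidazol-2-yl}amino)-1-methyl-1H-imidazole-2,5-dione (CNP0321799.0), via O-trimethylsilyl 1-methylparabanic acid 13 (not isolated)
Conditions: 12 (2 equiv.), N,O-bis(trimethylsilyl)acetamide (2 equiv.), MeCN, 80 °C, then evaporation; 11, toluene, 110 °C; MeOH on work-up
Reagents that add atoms: none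
Why: silylation turns the N3–H/C4=O lactam unit of 12 into an O-silyl imidate, and addition–elimination of the exocyclic amine at C4 with loss of trimethylsilanol gives the amidine, a known silyl-mediated condensation of 2-aminoimidazoles with parabanic acids that tolerates a free phenol.

**Compound list**
1 | 3-hydroxy-4,5-dimethoxybenzaldehyde | COc1cc(C=O)cc(O)c1OC | starting material
2 | 3,4-dimethoxy-5-(methoxymethoxy)benzaldehyde | COCOc1cc(C=O)cc(OC)c1OC | intermediate
3 | creatinine (2-amino-1-methyl-1,5-dihydro-4H-imidazol-4-one) | CN1CC(=O)N=C1N | starting material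
4 | (Z)-2-amino-5-[3,4-dimethoxy-5-(methoxymethoxy)benzylidene]-1-methyl-1,5-dihydro-4H-imidazol-4-one | CN1C(N)=NC(=O)/C1=C/c1cc(OCOC)c(OC)c(OC)c1 | intermediate
5 | rac-2-amino-5-[3,4-dimethoxy-5-(methoxymethoxy)benzyl]-1-methyl-1,5-dihydro-4H-imidazol-4-one (racemic) | CN1C(N)=NC(=O)C1Cc1cc(OCOC)c(OC)c(OC)c1 | intermediate
6 | rac-2-[bis(tert-butoxycarbonyl)amino]-5-[3,4-dimethoxy-5-(methoxymethoxy)benzyl]-1-methyl-1,5-dihydro-4H-imidazol-4-one (racemic) | CN1C(N(C(=O)OC(C)(C)C)C(=O)OC(C)(C)C)=NC(=O)C1Cc1cc(OCOC)c(OC)c(OC)c1 | intermediate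
7 | 2-[bis(tert-butoxycarbonyl)amino]-5-[3,4-dimethoxy-5-(methoxymethoxy)benzyl]-1-methyl-1H-imidazol-4-yl trifluoromethanesulfonate | Cn1c(N(C(=O)OC(C)(C)C)C(=O)OC(C)(C)C)nc(OS(=O)(=O)C(F)(F)F)c1Cc1cc(OCOC)c(OC)c(OC)c1 | intermediate
8 | 4-methoxybenzyl chloride | COc1ccc(CCl)cc1 | starting material
9 | 4-methoxybenzylzinc chloride | COc1ccc(C[Zn]Cl)cc1 | intermediate
10 | 2-[bis(tert-butoxycarbonyl)amino]-5-[3,4-dimethoxy-5-(methoxymethoxy)benzyl]-4-(4-methoxybenzyl)-1-methyl-1H-imidazole | Cn1c(N(C(=O)OC(C)(C)C)C(=O)OC(C)(C)C)nc(Cc2ccc(OC)cc2)c1Cc1cc(OCOC)c(OC)c(OC)c1 | intermediate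
11 | 2-amino-5-(3-hydroxy-4,5-dimethoxybenzyl)-4-(4-methoxybenzyl)-1-methyl-1H-imidazole | Cn1c(N)nc(Cc2ccc(OC)cc2)c1Cc1cc(O)c(OC)c(OC)c1 | intermediate
12 | 1-methylparabanic acid (1-methylimidazolidine-2,4,5-trione) | CN1C(=O)NC(=O)C1=O | starting material
13 | O-trimethylsilyl 1-methylparabanic acid (1-methyl-4-(trimethylsilyloxy)-1H-imidazole-2,5-dione) | CN1C(=O)N=C(O[Si](C)(C)C)C1=O | intermediate
14 | 4-({5-[(3-hydroxy-4,5-dimethoxyphenyl)methyl]-4-[(4-methoxyphenyl)methyl]-1-methyl-1H-imidazol-2-yl}amino)-1-methyl-1H-imidazole-2,5-dione | COc1ccc(Cc2nc(NC3=NC(=O)N(C)C3=O)n(C)c2Cc2cc(O)c(OC)c(OC)c2)cc1 | target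

**Step count**
Total steps: 9. Longest linear sequence: 8 steps (1 → 2 → 4 → 5 → 6 → 7 → 10 → 11 → 14); the zinc reagent 9 is a one-step branch.

**Steps most likely to fail**

1. Step 7 (Proposed new method). Oxidative addition into the C4–O bond of the electron-rich azole may be slow. S–O cleavage of the triflate, which returns the imidazolone, and Wurtz-type homocoupling of the benzylzinc reagent could then take over.
Fallback, known chemistry, with the polarity of the C4–CH2 bond reversed (imidazol-4-yl nucleophile, aldehyde electrophile); it sets out from 1 and comes back at 11. Compound 1 is benzylated (BnBr, K2CO3, DMF) to 3-(benzyloxy)-4,5-dimethoxybenzaldehyde F1. Commercial 4,5-diiodo-1-methylimidazole undergoes iodine–magnesium exchange at C5 with EtMgBr (THF, rt) to give (4-iodo-1-methyl-1H-imidazol-5-yl)magnesium bromide F2. Addition of F2 to F1 should give rac-[3-(benzyloxy)-4,5-dimethoxyphenyl](4-iodo-1-methyl-1H-imidazol-5-yl)methanol F3. iPrMgCl·LiCl (2.2 equiv., THF) deprotonates the hydroxyl group and exchanges the C4 iodine to give the C4-magnesiated chloromagnesium alkoxide F4. This adds to 4-methoxybenzaldehyde to give [3-(benzyloxy)-4,5-dimethoxyphenyl]{4-[hydroxy(4-methoxyphenyl)methyl]-1-methyl-1H-imidazol-5-yl}methanol F5 as a mixture of diastereomers. Ionic hydrogenation (Et3SiH, CF3CO2H, CH2Cl2) removes both benzylic hydroxyl groups to give 5-[3-(benzyloxy)-4,5-dimethoxybenzyl]-4-(4-methoxybenzyl)-1-methyl-1H-imidazole F6. n-BuLi (THF, −78 °C) lithiates C2 to give {5-[3-(benzyloxy)-4,5-dimethoxybenzyl]-4-(4-methoxybenzyl)-1-methyl-1H-imidazol-2-yl}lithium F7. Tosyl azide converts F7 into 2-azido-5-[3-(benzyloxy)-4,5-dimethoxybenzyl]-4-(4-methoxybenzyl)-1-methyl-1H-imidazole F8. Hydrogenation (H2, 10% Pd/C, MeOH) reduces the azide and cleaves the benzyl ether to give 11.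

2. Step 5 (Proposed new method). The ambident anion may be sulfonylated on N3 or C5 instead of oxygen, a Boc group may be transferred to the oxido oxygen, or the triflate may lose its sulfonyl group by hydrolysis during isolation.
Fallback, known chemistry, in which the creatinine ring is opened and the 2-aminoimidazole ring is rebuilt with the second benzyl group already in place; it sets out from 5 and comes back at 11. Hydrolysis of 5 with Ba(OH)2 (H2O, reflux) should give rac-N-methyl-3-[3,4-dimethoxy-5-(methoxymethoxy)phenyl]alanine F9. Boc2O and NaOH (dioxane–H2O) give rac-N-(tert-butoxycarbonyl)-N-methyl-3-[3,4-dimethoxy-5-(methoxymethoxy)phenyl]alanine F10. Coupling with MeNHOMe·HCl (EDC·HCl, HOBt, iPr2NEt, CH2Cl2) gives the Weinreb amide rac-tert-butyl {3-[3,4-dimethoxy-5-(methoxymethoxy)phenyl]-1-[methoxy(methyl)amino]-1-oxopropan-2-yl}(methyl)carbamate F11. Commercial 4-methoxybenzylmagnesium chloride (THF, 0 °C) gives the ketone rac-tert-butyl {1-[3,4-dimethoxy-5-(methoxymethoxy)phenyl]-4-(4-methoxyphenyl)-3-oxobutan-2-yl}(methyl)carbamate F12. HCl in MeOH removes the Boc and MOM groups to give rac-1-(3-hydroxy-4,5-dimethoxyphenyl)-4-(4-methoxyphenyl)-2-(methylamino)butan-2-one... more exactly rac-4-(3-hydroxy-4,5-dimethoxyphenyl)-1-(4-methoxyphenyl)-3-(methylamino)butan-2-one hydrochloride F13. Condensation of F13 with cyanamide (H2O–EtOH, pH 4.5, 95 °C) closes the ring to 11; the methylamino carbon becomes C5 and the ketone carbon becomes C4.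

3. Step 4. The second acylation may stop short and leave an acidic N–H, or the enol tautomer may be acylated on oxygen under DMAP catalysis, which would use up the C4 oxygen needed for step 5.
Fallback in which the NH2 group is masked as an N,N-dimethylformamidine, a single group that removes both N–H protons without an acylating agent; it sets out from 5 and comes back at 11. Heating 5 with Me2NCH(OMe)2 (toluene, 80 °C) should give rac-(E)-N'-{5-[3,4-dimethoxy-5-(methoxymethoxy)benzyl]-1-methyl-4-oxo-4,5-dihydro-1H-imidazol-2-yl}-N,N-dimethylformimidamide F14. KN(SiMe3)2 and PhNTf2 (THF, −78 to 0 °C) give 5-[3,4-dimethoxy-5-(methoxymethoxy)benzyl]-2-{(E)-[(dimethylamino)methylidene]amino}-1-methyl-1H-imidazol-4-yl trifluoromethanesulfonate F15. Coupling with 9 under Pd(OAc)2 and SPhos gives (E)-N'-{5-[3,4-dimethoxy-5-(methoxymethoxy)benzyl]-4-(4-methoxybenzyl)-1-methyl-1H-imidazol-2-yl}-N,N-dimethylformimidamide F16. Aqueous HCl in MeOH (60 °C) hydrolyses the amidine and the MOM ether to give 11.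

**Further compounds**
F1 | step 7 | 3-(benzyloxy)-4,5-dimethoxybenzaldehyde | COc1cc(C=O)cc(OCc2ccccc2)c1OC
F2 | step 7 | (4-iodo-1-methyl-1H-imidazol-5-yl)magnesium bromide | Cn1cnc(I)c1[Mg]Br
F3 | step 7 | rac-[3-(benzyloxy)-4,5-dimethoxyphenyl](4-iodo-1-methyl-1H-imidazol-5-yl)methanol | Cn1cnc(I)c1C(O)c1cc(OCc2ccccc2)c(OC)c(OC)c1
F4 | step 7 | C4-magnesiated chloromagnesium alkoxide of F3 | Cn1cnc([Mg]Cl)c1C(O[Mg]Cl)c1cc(OCc2ccccc2)c(OC)c(OC)c1
F5 | step 7 | [3-(benzyloxy)-4,5-dimethoxyphenyl]{4-[hydroxy(4-methoxyphenyl)methyl]-1-methyl-1H-imidazol-5-yl}methanol (mixture of diastereomers) | Cn1cnc(C(O)c2ccc(OC)cc2)c1C(O)c1cc(OCc2ccccc2)c(OC)c(OC)c1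
F6 | step 7 | 5-[3-(benzyloxy)-4,5-dimethoxybenzyl]-4-(4-methoxybenzyl)-1-methyl-1H-imidazole | Cn1cnc(Cc2ccc(OC)cc2)c1Cc1cc(OCc2ccccc2)c(OC)c(OC)c1
F7 | step 7 | {5-[3-(benzyloxy)-4,5-dimethoxybenzyl]-4-(4-methoxybenzyl)-1-methyl-1H-imidazol-2-yl}lithium | [Li]c1nc(Cc2ccc(OC)cc2)c(Cc2cc(OCc3ccccc3)c(OC)c(OC)c2)n1C
F8 | step 7 | 2-azido-5-[3-(benzyloxy)-4,5-dimethoxybenzyl]-4-(4-methoxybenzyl)-1-methyl-1H-imidazole | [N-]=[N+]=Nc1nc(Cc2ccc(OC)cc2)c(Cc2cc(OCc3ccccc3)c(OC)c(OC)c2)n1C
F9 | step 5 | rac-N-methyl-3-[3,4-dimethoxy-5-(methoxymethoxy)phenyl]alanine | CNC(Cc1cc(OCOC)c(OC)c(OC)c1)C(=O)O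
F10 | step 5 | rac-N-(tert-butoxycarbonyl)-N-methyl-3-[3,4-dimethoxy-5-(methoxymethoxy)phenyl]alanine | CN(C(=O)OC(C)(C)C)C(Cc1cc(OCOC)c(OC)c(OC)c1)C(=O)O
F11 | step 5 | rac-tert-butyl {3-[3,4-dimethoxy-5-(methoxymethoxy)phenyl]-1-[methoxy(methyl)amino]-1-oxopropan-2-yl}(methyl)carbamate | CON(C)C(=O)C(Cc1cc(OCOC)c(OC)c(OC)c1)N(C)C(=O)OC(C)(C)C
F12 | step 5 | rac-tert-butyl {1-[3,4-dimethoxy-5-(methoxymethoxy)phenyl]-4-(4-methoxyphenyl)-3-oxobutan-2-yl}(methyl)carbamate | COc1ccc(CC(=O)C(Cc2cc(OCOC)c(OC)c(OC)c2)N(C)C(=O)OC(C)(C)C)cc1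
F13 | step 5 | rac-4-(3-hydroxy-4,5-dimethoxyphenyl)-1-(4-methoxyphenyl)-3-(methylamino)butan-2-one hydrochloride | CNC(Cc1cc(O)c(OC)c(OC)c1)C(=O)Cc1ccc(OC)cc1.Cl
F14 | step 4 | rac-(E)-N'-{5-[3,4-dimethoxy-5-(methoxymethoxy)benzyl]-1-methyl-4-oxo-4,5-dihydro-1H-imidazol-2-yl}-N,N-dimethylformimidamide | CN1C(/N=C/N(C)C)=NC(=O)C1Cc1cc(OCOC)c(OC)c(OC)c1
F15 | step 4 | 5-[3,4-dimethoxy-5-(methoxymethoxy)benzyl]-2-{(E)-[(dimethylamino)methylidene]amino}-1-methyl-1H-imidazol-4-yl trifluoromethanesulfonate | Cn1c(/N=C/N(C)C)nc(OS(=O)(=O)C(F)(F)F)c1Cc1cc(OCOC)c(OC)c(OC)c1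
F16 | step 4 | (E)-N'-{5-[3,4-dimethoxy-5-(methoxymethoxy)benzyl]-4-(4-methoxybenzyl)-1-methyl-1H-imidazol-2-yl}-N,N-dimethylformimidamide | Cn1c(/N=C/N(C)C)nc(Cc2ccc(OC)cc2)c1Cc1cc(OCOC)c(OC)c(OC)c1
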